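**Retrosynthetic overview**
1. Target 12 ⇐ O‑debenzylation of lactol 11 ⇐ DIBAL partial reduction of lactone 10, the bis‑THF furofuranone.
2. 10 ⇐ intramolecular Mitsunobu etherification of 1,4‑diol 9 (ring 2, the C9–O–C7′ THF). The C7′–O bond is never broken, so C7′ keeps its configuration.
3. 9 ⇐ borane reduction of acid 8 ⇐ anti, trans‑selective aldol of the lactone enolate of 7 with aldehyde 4, which sets C8′ and C7′.
4. 7 (ring 1, the C7–O–C9′ γ‑lactone, formed first) ⇐ hydroxy acid 6 ⇐ Evans Mg‑catalysed anti‑aldol product 5 ⇐ imide 3 + aldehyde 4. Ar = 4‑(benzyloxy)‑3‑methoxyphenyl throughout.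

**Assumption:** I read the target SMILES literally. That means a trans ring fusion (H‑3a anti to H‑6a), each aryl anti to its neighbouring ring‑fusion H, and lactol carbon R (taken as the anomer obtained on equilibration). This differs from the cis‑fused (+)‑pinoresinol pattern.

---

**Step 1**
Reactants: 1 (4S)‑4‑benzyl‑1,3‑oxazolidin‑2‑one; 2 methyl 4‑chloro‑4‑oxobutanoate
Product: 3 (S)‑methyl 4‑(4‑benzyl‑2‑oxooxazolidin‑3‑yl)‑4‑oxobutanoate
Conditions: Et3N, DMAP (cat.), CH2Cl2, 0 °C → rt
Reagents that add atoms: none beyond the two reactants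
Why: N‑acylation of the oxazolidinone by the acid chloride puts the chiral auxiliary on the succinate half‑ester and creates no new stereocentre.

**Step 2**
Reactants: 3 imide; 4 4‑(benzyloxy)‑3‑methoxybenzaldehyde
Product: 5 methyl (3R,4S)‑3‑{[(4S)‑4‑benzyl‑2‑oxo‑1,3‑oxazolidin‑3‑yl]carbonyl}‑4‑[4‑(benzyloxy)‑3‑methoxyphenyl]‑4‑hydroxybutanoate
Conditions: MgBr2·OEt2 (10 mol %), Et3N, TMSCl, EtOAc, rt; then CF3CO2H, MeOH
Reagents that add atoms: none retained (TMSCl, C[Si](C)(C)Cl, gives only a transient O‑TMS ether that the TFA/MeOH work‑up removes)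
Why: This is the Evans Mg‑catalysed anti‑aldol reaction. A Z‑enolate adds to the aryl aldehyde through a chelated transition state, and the (S)‑benzyl auxiliary sets C8 (R) and C7 (S) with anti relative configuration.

**Step 3**
Reactants: 5
Product: 6 (2R)‑2‑{(S)‑[4‑(benzyloxy)‑3‑methoxyphenyl](hydroxy)methyl}‑4‑methoxy‑4‑oxobutanoic acid (auxiliary 1 is recovered)
Conditions: LiOH, H2O2, THF/H2O (3:1), 0 °C; then aqueous Na2SO3
Reagents that add atoms: hydrogen peroxide, OO (supplies the acid O–H oxygen via peracid, then reduced)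
Why: LiOOH attacks the exocyclic imide carbonyl selectively (Evans auxiliary cleavage), leaving the methyl ester and both stereocentres intact.

**Step 4**
Reactants: 6
Product: 7 (2S,3R)‑2‑[4‑(benzyloxy)‑3‑methoxyphenyl]‑5‑oxooxolane‑3‑carboxylic acid
Conditions: PPTS (cat.), toluene, 60 °C, 4 Å MS
Reagents that add atoms: none (MeOH is lost)
Why: The benzylic OH cyclises 5‑exo onto the C9′ methyl ester (γ‑hydroxy ester lactonisation, ring 1). No C–O bond at a stereocentre is broken, giving the cis‑2,3 lactone.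

**Step 5**
Reactants: 7 lactone acid; 4 aldehyde
Product: 8 (2S,3R,4S)‑2‑[4‑(benzyloxy)‑3‑methoxyphenyl]‑4‑{(R)‑[4‑(benzyloxy)‑3‑methoxyphenyl](hydroxy)methyl}‑5‑oxooxolane‑3‑carboxylic acid
Conditions: LDA (2.2 equiv), THF, −78 °C; then 4, −78 °C; NH4Cl quench
Reagents that add atoms: none beyond the aldehyde reactant
Why: In this dianion aldol, the carboxylate is not enolised and the lactone enolate forms. It adds to ArCHO anti to the cis aryl and carboxylate, so C8′ ends up trans to C8–C9. The E(O) lactone enolate reacts through a chair Zimmerman–Traxler transition state to give the anti aldol (C7′ R).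

**Step 6**
Reactants: 8
Product: 9 (3S,4S,5S)‑5‑[4‑(benzyloxy)‑3‑methoxyphenyl]‑3‑{(R)‑[4‑(benzyloxy)‑3‑methoxyphenyl](hydroxy)methyl}‑4‑(hydroxymethyl)oxolan‑2‑one
Conditions: BH3·SMe2, THF, 0 °C → rt; MeOH quench
Reagents that add atoms: none (BH3 only delivers hydride)
Why: Borane reduces the carboxylic acid faster than the lactone, giving the primary alcohol C9–OH. All stereocentres are untouched.

**Step 7**
Reactants: 9
Product: 10 (3S,3aS,6R,6aS)‑3,6‑bis[4‑(benzyloxy)‑3‑methoxyphenyl]tetrahydro‑1H,3H‑furo[3,4‑c]furan‑1‑one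
Conditions: PPh3, DIAD, THF, 0 °C → rt
Reagents that add atoms: none (Ph3P=O and the hydrazide are by‑products)
Why: This is a Mitsunobu cyclodehydration. The less hindered primary alcohol is activated, and the benzylic alkoxy oxygen closes the THF 5‑exo‑tet. The C7′–O bond is not cleaved, so C7′ is retained and the trans‑fused ring 2 forms under irreversible, non‑basic conditions.

**Step 8**
Reactants: 10
Product: 11 (1R,3S,3aS,6R,6aS)‑3,6‑bis[4‑(benzyloxy)‑3‑methoxyphenyl]tetrahydro‑1H,3H‑furo[3,4‑c]furan‑1‑ol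
Conditions: DIBAL‑H (1.1 equiv), CH2Cl2, −78 °C; Rochelle salt work‑up
Reagents that add atoms: none (hydride, then H from work‑up)
Why: Partial reduction of the lactone to the lactol (stable aluminium hemiacetal at −78 °C); the anomeric centre equilibrates through the open hydroxy‑aldehyde to the assumed (1R) anomer.

**Step 9**
Reactants: 11
Product: 12 target, (1R,3S,3aS,6R,6aS)‑3,6‑bis(4‑hydroxy‑3‑methoxyphenyl)tetrahydro‑1H,3H‑furo[3,4‑c]furan‑1‑ol
Conditions: H2 (1 atm), 10 % Pd/C, EtOAc, rt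
Reagents that add atoms: none (H2 only; toluene is lost)
Why: Hydrogenolysis of the two aryl benzyl ethers frees both phenols. The lactol, the ether rings and all stereocentres are unaffected under these neutral conditions.

---

**Compound list**

1 | (4S)‑4‑benzyl‑1,3‑oxazolidin‑2‑one | O=C1N[C@@H](Cc2ccccc2)CO1 | starting material
2 | methyl 4‑chloro‑4‑oxobutanoate | COC(=O)CCC(=O)Cl | starting material
3 | (S)‑methyl 4‑(4‑benzyl‑2‑oxooxazolidin‑3‑yl)‑4‑oxobutanoate | COC(=O)CCC(=O)N1[C@@H](Cc2ccccc2)COC1=O | intermediate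
4 | 4‑(benzyloxy)‑3‑methoxybenzaldehyde | COc1cc(C=O)ccc1OCc1ccccc1 | starting material
5 | anti‑aldol imide (3R,4S) | COc1cc([C@@H](O)[C@@H](CC(=O)OC)C(=O)N2[C@@H](Cc3ccccc3)COC2=O)ccc1OCc1ccccc1 | intermediate
6 | hydroxy acid methyl ester (2R, S‑carbinol) | COc1cc([C@@H](O)[C@@H](CC(=O)OC)C(=O)O)ccc1OCc1ccccc1 | intermediate
7 | cis‑lactone acid (2S,3R) | COc1cc([C@H]2OC(=O)C[C@H]2C(=O)O)ccc1OCc1ccccc1 | intermediate
8 | aldol lactone acid (2S,3R,4S; carbinol R) | COc1cc([C@H]2OC(=O)[C@H]([C@@H](O)c3ccc(OCc4ccccc4)c(OC)c3)[C@H]2C(=O)O)ccc1OCc1ccccc1 | intermediate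
9 | diol lactone (3S,4S,5S; carbinol R) | COc1cc([C@H]2OC(=O)[C@H]([C@@H](O)c3ccc(OCc4ccccc4)c(OC)c3)[C@H]2CO)ccc1OCc1ccccc1 | intermediate
10 | trans‑fused bis‑THF lactone, dibenzyl ether | COc1cc([C@H]2OC(=O)[C@H]3[C@H]2CO[C@H]3c2ccc(OCc4ccccc4)c(OC)c2)ccc1OCc1ccccc1 | intermediate
11 | lactol dibenzyl ether | COc1cc([C@H]2O[C@@H](O)[C@H]3[C@H]2CO[C@H]3c2ccc(OCc4ccccc4)c(OC)c2)ccc1OCc1ccccc1 | intermediate
12 | (1R,3S,3aS,6R,6aS)‑3,6‑bis(4‑hydroxy‑3‑methoxyphenyl)tetrahydro‑1H,3H‑furo[3,4‑c]furan‑1‑ol (target) | COc1cc([C@H]2O[C@@H](O)[C@H]3[C@H]2CO[C@H]3c2ccc(O)c(OC)c2)ccc1O | target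
F1 | (4R)‑4‑benzyl‑1,3‑oxazolidin‑2‑one | O=C1N[C@H](Cc2ccccc2)CO1 | starting material
F2 | (R)‑methyl 4‑(4‑benzyl‑2‑oxooxazolidin‑3‑yl)‑4‑oxobutanoate | COC(=O)CCC(=O)N1[C@H](Cc2ccccc2)COC1=O | intermediate
F3 | anti‑aldol imide (3R,4S) bearing the (R)‑auxiliary | COc1cc([C@@H](O)[C@@H](CC(=O)OC)C(=O)N2[C@H](Cc3ccccc3)COC2=O)ccc1OCc1ccccc1 | intermediate

---

**Total step count:** 9.
**Longest linear sequence:** 9 steps (1 → 3 → 5 → 6 → 7 → 8 → 9 → 10 → 11 → 12); aldehyde 4 is used in steps 2 and 5.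

**Three steps most likely to fail**
1. **Step 7 (ring‑2 closure).** Forming the strained trans‑fused bicycle may fail. Competing outcomes are elimination to a styrene, benzylic ionisation, or translactonisation of the primary alcohol onto the lactone.
   Fallback: change the order. Reduce the lactone to its methyl lactol acetal (DIBAL; MeOH, PPTS) so C8′ cannot epimerise. Close ring 2 through the primary iodide or tosylate with Ag2O or NaH, then unmask the lactol with aqueous acid.
2. **Step 5 (lactone aldol).** The C7′ diastereoselectivity may be poor, and retro‑aldol is possible.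
   Fallback: change the bond construction. C‑acylate the lactone enolate with the aroyl chloride to give a β‑keto lactone, then set C7′ and C8′ by Noyori Ru‑TsDPEN dynamic‑kinetic transfer hydrogenation (HCO2H/Et3N).
3. **Step 2 (anti‑aldol).** The Mg‑catalysed reaction on this α‑CH2CO2Me imide with an electron‑rich aldehyde may give low anti selectivity, and I assumed the (S)‑auxiliary gives the (3R,4S) adduct.
   Fallback: use the Evans syn‑aldol (Bu2BOTf, Et3N) on the (R)‑imide F2 (made from F1 and 2 as in step 1), then invert the benzylic alcohol by Mitsunobu (p‑nitrobenzoic acid, then K2CO3/MeOH) to give F3, which replaces 5 in step 3. If the wrong enantiomer results, use the (S)‑auxiliary in this fallback, or the (R)‑auxiliary in step 2, and re‑map.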